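## Retrosynthetic overview

1. Feature: ring B (C5–C10) carries oxygen on the neighbouring carbons C6 and C7, the tetrasubstituted C8=C9 alkene, and the methyl-bearing quaternary C10 para to C7. It is a dearomatized 2-alkoxy-4-methylphenol whose para carbon is C10, so the target is traced back (redox at C5/C6/C7, acetates) to a 6-alkoxy-5,8-dien-7-one.
2. Key disconnection C1–C10: the C7 phenoxide of a hexasubstituted arene is alkylated through its para carbon by a primary bromide tethered from C5. Ring B is the arene and is present from step 1; ring A is closed last.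
3. Arene: the side chain is joined at C9 by B-alkyl Suzuki coupling (Z-alkene bought in with (Z)-3-methylpent-2-en-4-yn-1-ol). The quaternary C4 and the O6/O7 differentiation come from a Friedel–Crafts/lactonization of 3,5-dimethylcatechol with methyl 3-methylbut-2-enoate; C1 comes from a Wittig methylenation.
4. After ring closure: enol ether to diosphenol; hydride sets C5 (α-H) and C6 (β-OH); C7 is re-oxidized and then reduced by delivery from the 6β-hydroxyl (7α-OH); acetylation and desilylation finish.

Key step: step 13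

Remarks and assumptions:
- Labdane numbering is used for all intermediates (ring A: C1–C5, C10; ring B: C5–C10; side chain C11–C15); β is the face of the C10 methyl group.
- A free 6,7-diketone is not expected: it would sit as its enol (6-hydroxy-5-en-7-one). A C7 carbinol next to the 5-en-6-yl ether would ionize to an arenium ion with acid. Therefore O6 carries a methoxymethyl group, which is removed with mild acid while C7 is still a ketone, and the enol itself is reduced.
- C15–OH is carried as its TBDPS ether so that it outlasts the acid step; O7 carries a temporary TIPS group.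
- 2-Hydroxy-3,5-dimethylbenzaldehyde is taken as a commercial building block.
- The enantiomeric series of the phase-transfer catalyst (cinchonine- or cinchonidine-derived) is to be fixed by screening so that (10R)-20 results.

## Route

Step 1
Reactants: 1 2-hydroxy-3,5-dimethylbenzaldehyde
Product: 3 3,5-dimethylbenzene-1,2-diol, via aryl formate 2 (not isolated)
Conditions: 30% H2O2, NaOH, H2O–THF, 0 °C → rt; then HCl (aq)
Reagents that add atoms: hydrogen peroxide, OO
Why: Dakin oxidation, in which the hydroperoxide adduct of the ortho-hydroxy aldehyde rearranges by aryl migration to the formate 2, which is saponified in the flask to the catechol.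

Step 2
Reactants: 3 3,5-dimethylbenzene-1,2-diol; 4 methyl 3-methylbut-2-enoate
Product: 5 8-hydroxy-4,4,5,7-tetramethylchroman-2-one
Conditions: MeSO3H, 70 °C, N2
Reagents that add atoms: none
Why: Friedel–Crafts conjugate alkylation with lactonization (the reaction that gives the "trimethyl-lock" lactone from 3,5-dimethylphenol); only the hydroxyl with a free ortho carbon (O6 next to C5) can close the lactone, so the quaternary C4 is placed on C5, the two oxygens are told apart and C9 stays open.

Step 3
Reactants: 5 8-hydroxy-4,4,5,7-tetramethylchroman-2-one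
Product: 6 4,4,5,7-tetramethyl-8-(triisopropylsilyloxy)chroman-2-one
Conditions: i-Pr3SiOTf, 2,6-lutidine, CH2Cl2, 0 °C → rt
Reagents that add atoms: triisopropylsilyl trifluoromethanesulfonate, CC(C)[Si](OS(=O)(=O)C(F)(F)F)(C(C)C)C(C)C
Why: silylation of the free O7 phenol; the bulky TIPS group is chosen because it should not migrate to the far more hindered O6 when that oxygen is later released as a phenoxide.

Step 4
Reactants: 6 4,4,5,7-tetramethyl-8-(triisopropylsilyloxy)chroman-2-one
Product: 7 4,4,5,7-tetramethyl-8-(triisopropylsilyloxy)chroman-2-ol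
Conditions: i-Bu2AlH (1.1 equiv), CH2Cl2, −78 °C; KNaC4H4O6 (aq) work-up
Reagents that add atoms: none
Why: partial reduction of the aryl lactone, which should stop at the aluminium hemiacetal at low temperature and give the lactol (racemic at C2, of no consequence).

Step 5
Reactants: 7 4,4,5,7-tetramethyl-8-(triisopropylsilyloxy)chroman-2-ol
Product: 9 [2-(methoxymethoxy)-4,6-dimethyl-3-(2-methylpent-4-en-2-yl)phenoxy]triisopropylsilane, via phenol 8 (not isolated)
Conditions: Ph3PCH3Br, KN(SiMe3)2, THF, 0 → 40 °C; then MOMCl, 0 °C → rt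
Reagents that add atoms: methyltriphenylphosphonium bromide, C[P+](c1ccccc1)(c1ccccc1)c1ccccc1.[Br-]; chloromethyl methyl ether, COCCl
Why: Wittig methylenation of the hydroxy aldehyde in equilibrium with the lactol (the phenoxide form opens the ring under the basic conditions) brings in C1, and the potassium phenoxide of 8 left in the flask is O-alkylated by MOMCl (Williamson ether synthesis).

Step 6
Reactants: 9 [2-(methoxymethoxy)-4,6-dimethyl-3-(2-methylpent-4-en-2-yl)phenoxy]triisopropylsilane
Product: 11 4-[2-(methoxymethoxy)-4,6-dimethyl-3-(triisopropylsilyloxy)phenyl]-4-methylpentan-1-ol, via alkylborane 10 (not isolated)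
Conditions: 9-BBN, THF, 0 °C → rt; then NaOAc (aq), 30% H2O2, 0 °C → rt
Reagents that add atoms: hydrogen peroxide, OO
Why: anti-Markovnikov hydroboration of the monosubstituted alkene and oxidation of the C–B bond, buffered with acetate so that the aryl silyl ether and the MOM ether survive.

Step 7
Reactants: 11 4-[2-(methoxymethoxy)-4,6-dimethyl-3-(triisopropylsilyloxy)phenyl]-4-methylpentan-1-ol
Product: 12 4-[5-bromo-2-(methoxymethoxy)-4,6-dimethyl-3-(triisopropylsilyloxy)phenyl]-4-methylpentan-1-ol
Conditions: NBS, MeCN, 0 °C, dark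
Reagents that add atoms: N-bromosuccinimide, O=C1CCC(=O)N1Br
Why: electrophilic aromatic bromination at the only ring C–H (C9), which is para to the OMOM group, so the regiochemistry is fixed by the substitution pattern.

Step 8
Reactants: 13 (Z)-3-methylpent-2-en-4-yn-1-ol
Product: 14 tert-butyl{[(2Z)-3-methylpent-2-en-4-yn-1-yl]oxy}diphenylsilane
Conditions: t-BuPh2SiCl, imidazole, CH2Cl2, 0 °C → rt
Reagents that add atoms: tert-butyl(chloro)diphenylsilane, CC(C)(C)[Si](Cl)(c1ccccc1)c1ccccc1
Why: standard silylation of the primary allylic alcohol; the TBDPS ether is chosen to outlast the later acid step.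

Step 9
Reactants: 14 tert-butyl{[(2Z)-3-methylpent-2-en-4-yn-1-yl]oxy}diphenylsilane
Product: 15 tert-butyl{[(2Z)-3-methylpenta-2,4-dien-1-yl]oxy}diphenylsilane
Conditions: H2 (1 atm), Pd/CaCO3 poisoned with Pb(OAc)2, quinoline, hexane–EtOAc, rt
Reagents that add atoms: none
Why: Lindlar semi-hydrogenation of the terminal alkyne to the vinyl group, which should leave the trisubstituted Z-alkene untouched.

Step 10
Reactants: 15 tert-butyl{[(2Z)-3-methylpenta-2,4-dien-1-yl]oxy}diphenylsilane; 12 4-[5-bromo-2-(methoxymethoxy)-4,6-dimethyl-3-(triisopropylsilyloxy)phenyl]-4-methylpentan-1-ol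
Product: 17 4-{5-[(3Z)-5-(tert-butyldiphenylsilyloxy)-3-methylpent-3-en-1-yl]-2-(methoxymethoxy)-4,6-dimethyl-3-(triisopropylsilyloxy)phenyl}-4-methylpentan-1-ol, via alkylborane 16 (not isolated)
Conditions: 15, 9-BBN, THF, 0 °C → rt; then 12, Pd(OAc)2 (5 mol%), SPhos (10 mol%), K3PO4 (3 M aq), THF, 65 °C
Reagents that add atoms: none
Why: B-alkyl Suzuki–Miyaura coupling, in which 9-BBN adds to the terminal CH2 of the diene (homoallylic borane, Z-alkene kept) and the dialkylbiarylphosphine ligand lets zerovalent palladium insert into the electron-rich, di-ortho-substituted C9–Br bond.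

Step 11
Reactants: 17 4-{5-[(3Z)-5-(tert-butyldiphenylsilyloxy)-3-methylpent-3-en-1-yl]-2-(methoxymethoxy)-4,6-dimethyl-3-(triisopropylsilyloxy)phenyl}-4-methylpentan-1-ol
Product: 18 5-[(3Z)-5-(tert-butyldiphenylsilyloxy)-3-methylpent-3-en-1-yl]-3-(5-hydroxy-2-methylpentan-2-yl)-2-(methoxymethoxy)-4,6-dimethylphenol
Conditions: Bu4NF (1.1 equiv), THF, 0 °C; NH4Cl (aq)
Reagents that add atoms: none
Why: fluoride desilylation, selective because an aryl silyl ether (phenoxide leaving group) is cleaved much faster than the primary alkyl TBDPS ether; no alkyl halide is present yet, so the phenoxide cannot cyclize early.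

Step 12
Reactants: 18 5-[(3Z)-5-(tert-butyldiphenylsilyloxy)-3-methylpent-3-en-1-yl]-3-(5-hydroxy-2-methylpentan-2-yl)-2-(methoxymethoxy)-4,6-dimethylphenol
Product: 19 3-(5-bromo-2-methylpentan-2-yl)-5-[(3Z)-5-(tert-butyldiphenylsilyloxy)-3-methylpent-3-en-1-yl]-2-(methoxymethoxy)-4,6-dimethylphenol
Conditions: CBr4, PPh3, 2,6-lutidine, CH2Cl2, 0 °C
Reagents that add atoms: tetrabromomethane, BrC(Br)(Br)Br
Why: Appel reaction at the primary alcohol; the hindered phenol cannot be substituted and stays protonated under the weakly basic buffer, which also protects the MOM ether.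

Step 13
Reactants: 19 3-(5-bromo-2-methylpentan-2-yl)-5-[(3Z)-5-(tert-butyldiphenylsilyloxy)-3-methylpent-3-en-1-yl]-2-(methoxymethoxy)-4,6-dimethylphenol
Product: 20 (10R)-15-(tert-butyldiphenylsilyloxy)-6-(methoxymethoxy)labda-5,8,13Z-trien-7-one
Conditions: O-allyl-N-(9-anthracenylmethyl)cinchoninium or -cinchonidinium bromide (10 mol%, the series that gives 20), CsOH·H2O (5 equiv), toluene–CH2Cl2 (7:3), −40 → −20 °C
Reagents that add atoms: none
Why: Proposed new method: the phenoxide of 19, ion-paired with the chiral ammonium cation, is an ambident nucleophile whose para carbon (C10) displaces the primary bromide at C1 in an intramolecular SN2 reaction and leaves ring B as a cross-conjugated cyclohexa-2,5-dienone; the closest known reactions are the base-mediated intramolecular para-C-alkylation of phenols to fused dienones (racemic) and the chiral quaternary ammonium phase-transfer alkylation of enolates. Ring A closes in the 6-exo-tet mode, helped by the gem-dimethyl group at C4. The only new stereocentre, C10, has no substrate control because 19 is achiral; it has to be set by the chiral cation shielding one face of the arene in the ion pair, and the catalyst series is chosen by screening. The step needs C- over O-alkylation and para (C10) over ortho attack: closure through O7 or C8 would need an eight-membered ring, and the competing six-membered closure onto C6 is disfavoured because that carbon carries the inductively withdrawing OMOM group, would give the less stable linearly conjugated 2,4-dienone, and a loose ammonium ion pair in a non-polar solvent favours the para position.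

Step 14
Reactants: 20 (10R)-15-(tert-butyldiphenylsilyloxy)-6-(methoxymethoxy)labda-5,8,13Z-trien-7-one
Product: 21 (10R)-15-(tert-butyldiphenylsilyloxy)-6-hydroxylabda-5,8,13Z-trien-7-one
Conditions: HCl (0.1 M, from AcCl) in MeOH–CH2Cl2, 0 °C → rt
Reagents that add atoms: none
Why: acid-catalysed transacetalization of the enol MOM ether to methanol releases the diosphenol while C7 is still a ketone (no ionizable dienyl carbinol present); the primary TBDPS ether should tolerate dilute HCl in methanol.

Step 15
Reactants: 21 (10R)-15-(tert-butyldiphenylsilyloxy)-6-hydroxylabda-5,8,13Z-trien-7-one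
Product: 23 (5S,6S,10S)-15-(tert-butyldiphenylsilyloxy)labda-8,13Z-diene-6β,7ξ-diol, via hydroxy ketone 22 (not isolated)
Conditions: NaBH4 (excess), MeOH–THF, 0 °C → rt; NH4Cl (aq)
Reagents that add atoms: none
Why: borohydride reduction of a diosphenol to the 1,2-diol, in which hydride adds to C7 (either face), the remaining C5=C6 enolate is protonated at C5 on the α face opposite the C10 and 4β methyl groups (trans-fused ketone 22), and the C6 ketone is then reduced from the open α face to the axial 6β-alcohol as is usual for 6-oxo-4,4,10-trimethyldecalins; C7 is left as a mixture that the next step erases.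

Step 16
Reactants: 23 (5S,6S,10S)-15-(tert-butyldiphenylsilyloxy)labda-8,13Z-diene-6β,7ξ-diol
Product: 24 (5S,6S,10S)-15-(tert-butyldiphenylsilyloxy)-6β-hydroxylabda-8,13Z-dien-7-one
Conditions: MnO2 (activated, excess), CH2Cl2, rt
Reagents that add atoms: none
Why: chemoselective oxidation of the allylic C7 carbinol, which converges both C7 epimers on one enone, while the hindered non-allylic 6β-hydroxyl should not react.

Step 17
Reactants: 24 (5S,6S,10S)-15-(tert-butyldiphenylsilyloxy)-6β-hydroxylabda-8,13Z-dien-7-one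
Product: 25 (5S,6S,7S,10S)-15-(tert-butyldiphenylsilyloxy)labda-8,13Z-diene-6β,7α-diol
Conditions: Me4NBH(OAc)3 (5 equiv), MeCN–AcOH (1:1), −30 → 0 °C
Reagents that add atoms: none
Why: hydroxyl-directed triacetoxyborohydride reduction (Saksena–Evans type), in which the borohydride bound to the 6β-oxygen delivers hydride to the β face of C7 and so gives the trans (6β,7α) diol, the enone being inert to the unbound reagent.

Step 18
Reactants: 25 (5S,6S,7S,10S)-15-(tert-butyldiphenylsilyloxy)labda-8,13Z-diene-6β,7α-diol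
Product: 26 (5S,6S,7S,10S)-6β,7α-diacetoxy-15-(tert-butyldiphenylsilyloxy)labda-8,13Z-diene
Conditions: Ac2O, DMAP, Et3N, CH2Cl2, rt → 40 °C
Reagents that add atoms: acetic anhydride, CC(=O)OC(C)=O
Why: DMAP-catalysed acetylation of both secondary alcohols; the hindered axial 6β-hydroxyl needs the N-acetylpyridinium species and gentle heating.

Step 19
Reactants: 26 (5S,6S,7S,10S)-6β,7α-diacetoxy-15-(tert-butyldiphenylsilyloxy)labda-8,13Z-diene
Product: 27 (5S,6S,7S,10S)-6β,7α-diacetoxylabda-8,13Z-dien-15-ol
Conditions: Bu4NF, AcOH (1:1), THF, rt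
Reagents that add atoms: none
Why: fluoride cleavage of the primary silyl ether, buffered with acetic acid so that the two acetates neither migrate nor hydrolyse.

## Compound list

1 | 2-hydroxy-3,5-dimethylbenzaldehyde | O=Cc1cc(C)cc(C)c1O | starting material
2 | 2-hydroxy-3,5-dimethylphenyl formate | O=COc1cc(C)cc(C)c1O | intermediate (not isolated)
3 | 3,5-dimethylbenzene-1,2-diol | Oc1cc(C)cc(C)c1O | intermediate
4 | methyl 3-methylbut-2-enoate | COC(=O)C=C(C)C | starting material
5 | 8-hydroxy-4,4,5,7-tetramethylchroman-2-one | O=C1CC(C)(C)c2c(C)cc(C)c(O)c2O1 | intermediate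
6 | 4,4,5,7-tetramethyl-8-(triisopropylsilyloxy)chroman-2-one | O=C1CC(C)(C)c2c(C)cc(C)c(O[Si](C(C)C)(C(C)C)C(C)C)c2O1 | intermediate
7 | 4,4,5,7-tetramethyl-8-(triisopropylsilyloxy)chroman-2-ol (racemic lactol) | OC1CC(C)(C)c2c(C)cc(C)c(O[Si](C(C)C)(C(C)C)C(C)C)c2O1 | intermediate
8 | 3,5-dimethyl-2-(2-methylpent-4-en-2-yl)-6-(triisopropylsilyloxy)phenol (formed as its potassium salt) | Oc1c(C(C)(C)CC=C)c(C)cc(C)c1O[Si](C(C)C)(C(C)C)C(C)C | intermediate (not isolated)
9 | [2-(methoxymethoxy)-4,6-dimethyl-3-(2-methylpent-4-en-2-yl)phenoxy]triisopropylsilane | COCOc1c(C(C)(C)CC=C)c(C)cc(C)c1O[Si](C(C)C)(C(C)C)C(C)C | intermediate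
10 | 9-{4-[2-(methoxymethoxy)-4,6-dimethyl-3-(triisopropylsilyloxy)phenyl]-4-methylpentyl}-9-borabicyclo[3.3.1]nonane | COCOc1c(C(C)(C)CCCB2C3CCCC2CCC3)c(C)cc(C)c1O[Si](C(C)C)(C(C)C)C(C)C | intermediate (not isolated)
11 | 4-[2-(methoxymethoxy)-4,6-dimethyl-3-(triisopropylsilyloxy)phenyl]-4-methylpentan-1-ol | COCOc1c(C(C)(C)CCCO)c(C)cc(C)c1O[Si](C(C)C)(C(C)C)C(C)C | intermediate
12 | 4-[5-bromo-2-(methoxymethoxy)-4,6-dimethyl-3-(triisopropylsilyloxy)phenyl]-4-methylpentan-1-ol | COCOc1c(C(C)(C)CCCO)c(C)c(Br)c(C)c1O[Si](C(C)C)(C(C)C)C(C)C | intermediate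
13 | (Z)-3-methylpent-2-en-4-yn-1-ol | C#C/C(C)=C\CO | starting material
14 | tert-butyl{[(2Z)-3-methylpent-2-en-4-yn-1-yl]oxy}diphenylsilane | C#C/C(C)=C\CO[Si](c1ccccc1)(c1ccccc1)C(C)(C)C | intermediate
15 | tert-butyl{[(2Z)-3-methylpenta-2,4-dien-1-yl]oxy}diphenylsilane | C=C/C(C)=C\CO[Si](c1ccccc1)(c1ccccc1)C(C)(C)C | intermediate
16 | 9-[(3Z)-5-(tert-butyldiphenylsilyloxy)-3-methylpent-3-en-1-yl]-9-borabicyclo[3.3.1]nonane | B1(CC/C(C)=C\CO[Si](c2ccccc2)(c2ccccc2)C(C)(C)C)C2CCCC1CCC2 | intermediate (not isolated)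
17 | 4-{5-[(3Z)-5-(tert-butyldiphenylsilyloxy)-3-methylpent-3-en-1-yl]-2-(methoxymethoxy)-4,6-dimethyl-3-(triisopropylsilyloxy)phenyl}-4-methylpentan-1-ol | COCOc1c(C(C)(C)CCCO)c(C)c(CC/C(C)=C\CO[Si](c2ccccc2)(c2ccccc2)C(C)(C)C)c(C)c1O[Si](C(C)C)(C(C)C)C(C)C | intermediate
18 | 5-[(3Z)-5-(tert-butyldiphenylsilyloxy)-3-methylpent-3-en-1-yl]-3-(5-hydroxy-2-methylpentan-2-yl)-2-(methoxymethoxy)-4,6-dimethylphenol | COCOc1c(C(C)(C)CCCO)c(C)c(CC/C(C)=C\CO[Si](c2ccccc2)(c2ccccc2)C(C)(C)C)c(C)c1O | intermediate
19 | 3-(5-bromo-2-methylpentan-2-yl)-5-[(3Z)-5-(tert-butyldiphenylsilyloxy)-3-methylpent-3-en-1-yl]-2-(methoxymethoxy)-4,6-dimethylphenol (key-step precursor) | COCOc1c(C(C)(C)CCCBr)c(C)c(CC/C(C)=C\CO[Si](c2ccccc2)(c2ccccc2)C(C)(C)C)c(C)c1O | intermediate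
20 | (10R)-15-(tert-butyldiphenylsilyloxy)-6-(methoxymethoxy)labda-5,8,13Z-trien-7-one (key-step product) | COCOC=1C(=O)C(C)=C(CC/C(C)=C\CO[Si](c3ccccc3)(c3ccccc3)C(C)(C)C)[C@@]2(C)CCCC(C)(C)C=12 | intermediate
21 | (10R)-15-(tert-butyldiphenylsilyloxy)-6-hydroxylabda-5,8,13Z-trien-7-one (diosphenol) | OC=1C(=O)C(C)=C(CC/C(C)=C\CO[Si](c3ccccc3)(c3ccccc3)C(C)(C)C)[C@@]2(C)CCCC(C)(C)C=12 | intermediate
22 | (5S,10S)-15-(tert-butyldiphenylsilyloxy)-7ξ-hydroxylabda-8,13Z-dien-6-one (5α-H; C7 epimers) | O=C1C(O)C(C)=C(CC/C(C)=C\CO[Si](c3ccccc3)(c3ccccc3)C(C)(C)C)[C@@]2(C)CCCC(C)(C)[C@H]12 | intermediate (not isolated)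
23 | (5S,6S,10S)-15-(tert-butyldiphenylsilyloxy)labda-8,13Z-diene-6β,7ξ-diol (C7 epimers) | O[C@@H]1C(O)C(C)=C(CC/C(C)=C\CO[Si](c3ccccc3)(c3ccccc3)C(C)(C)C)[C@@]2(C)CCCC(C)(C)[C@H]12 | intermediate
24 | (5S,6S,10S)-15-(tert-butyldiphenylsilyloxy)-6β-hydroxylabda-8,13Z-dien-7-one | O[C@@H]1C(=O)C(C)=C(CC/C(C)=C\CO[Si](c3ccccc3)(c3ccccc3)C(C)(C)C)[C@@]2(C)CCCC(C)(C)[C@H]12 | intermediate
25 | (5S,6S,7S,10S)-15-(tert-butyldiphenylsilyloxy)labda-8,13Z-diene-6β,7α-diol | O[C@@H]1[C@@H](O)C(C)=C(CC/C(C)=C\CO[Si](c3ccccc3)(c3ccccc3)C(C)(C)C)[C@@]2(C)CCCC(C)(C)[C@H]12 | intermediate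
26 | (5S,6S,7S,10S)-6β,7α-diacetoxy-15-(tert-butyldiphenylsilyloxy)labda-8,13Z-diene | CC(=O)O[C@@H]1[C@@H](OC(C)=O)C(C)=C(CC/C(C)=C\CO[Si](c3ccccc3)(c3ccccc3)C(C)(C)C)[C@@]2(C)CCCC(C)(C)[C@H]12 | intermediate
27 | (5S,6S,7S,10S)-6β,7α-diacetoxylabda-8,13Z-dien-15-ol (CNP0187815.3) | CC(=O)O[C@@H]1[C@@H](OC(C)=O)C(C)=C(CC/C(C)=C\CO)[C@@]2(C)CCCC(C)(C)[C@H]12 | target

## Step count and risks

Total step count: 19. Longest linear sequence: 17 steps (steps 1–7 and 10–19, from 1 to 27); steps 8 and 9 prepare the side-chain fragment.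

Steps most likely to fail:

1. Step 13 (proposed new method). The ion pair may not discriminate the two faces of the arene (low enantioselectivity), the tether may close onto C6 instead of C10, or phase transfer of the hindered phenoxide may be slow enough for loss of HBr to compete. Fallback: set out from 19 and run the cyclization in its known racemic form with KOt-Bu in t-BuOH–THF (para-C-alkylation of a potassium phenoxide in a polar medium), which should give the racemic dienone F1. The enantiomers are then separated by preparative chromatography on a chiral stationary phase (cellulose tris(3,5-dimethylphenylcarbamate)). The (10R) enantiomer is compound 20, where the route is rejoined.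

2. Step 15. The diosphenol is deprotonated under the reaction conditions and its anion may take up hydride only slowly; the intermediate ketol may also isomerize through its enediol before the C6 carbonyl is reduced, which would erode the configuration at C6. Fallback: set out from 21 and acetylate the enol (Ac2O, pyridine, DMAP) to the enol acetate F2. Reduce this neutral dienone with NaBH4 in MeOH–THF at −20 °C: the C7 alkoxide should take over the acetyl group from the neighbouring enol oxygen, and the released C6 enolate ketonizes (α-protonation at C5) and is reduced from the α face. This should give the 7-acetate F3 as a C7 mixture, and methanolysis (K2CO3, MeOH) returns to compound 23.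

3. Step 17. The 6β-hydroxyl, flanked by two syn-axial methyl groups, may exchange onto boron too slowly, so that either no reduction or an undirected α-face reduction takes place. Fallback: set out from 24 and reduce under Luche conditions (NaBH4, CeCl3·7H2O, MeOH, −78 °C; hydride from the open α face) to the cis-diol F4. Invert the allylic C7 carbinol by Mitsunobu reaction with acetic acid (PPh3, DIAD, toluene, 0 °C → rt) to the 7α-acetate F5; the hindered 6β-hydroxyl is not activated and, being cis, cannot close an epoxide. Acetylate the remaining 6β-hydroxyl (Ac2O, DMAP, Et3N) to arrive at compound 26.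

Further compounds

F1 | step 13 | racemic 15-(tert-butyldiphenylsilyloxy)-6-(methoxymethoxy)labda-5,8,13Z-trien-7-one | COCOC=1C(=O)C(C)=C(CC/C(C)=C\CO[Si](c3ccccc3)(c3ccccc3)C(C)(C)C)C2(C)CCCC(C)(C)C=12
F2 | step 15 | (10R)-6-acetoxy-15-(tert-butyldiphenylsilyloxy)labda-5,8,13Z-trien-7-one | CC(=O)OC=1C(=O)C(C)=C(CC/C(C)=C\CO[Si](c3ccccc3)(c3ccccc3)C(C)(C)C)[C@@]2(C)CCCC(C)(C)C=12
F3 | step 15 | (5S,6S,10S)-7ξ-acetoxy-15-(tert-butyldiphenylsilyloxy)labda-8,13Z-dien-6β-ol (C7 epimers) | O[C@@H]1C(OC(C)=O)C(C)=C(CC/C(C)=C\CO[Si](c3ccccc3)(c3ccccc3)C(C)(C)C)[C@@]2(C)CCCC(C)(C)[C@H]12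
F4 | step 17 | (5S,6S,7R,10S)-15-(tert-butyldiphenylsilyloxy)labda-8,13Z-diene-6β,7β-diol | O[C@@H]1[C@H](O)C(C)=C(CC/C(C)=C\CO[Si](c3ccccc3)(c3ccccc3)C(C)(C)C)[C@@]2(C)CCCC(C)(C)[C@H]12
F5 | step 17 | (5S,6S,7S,10S)-7α-acetoxy-15-(tert-butyldiphenylsilyloxy)labda-8,13Z-dien-6β-ol | O[C@@H]1[C@@H](OC(C)=O)C(C)=C(CC/C(C)=C\CO[Si](c3ccccc3)(c3ccccc3)C(C)(C)C)[C@@]2(C)CCCC(C)(C)[C@H]12
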